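## The problem

Target 18 is 3,5,7-trihydroxyflavone carrying a 1-(4-hydroxy-3-methoxyphenyl)prop-2-en-1-yl group on C8. Rings A and C form a 4H-chromen-4-one, and ring B is an unsubstituted phenyl on C2. The only stereocentre is the (R)-configured carbon Cα, which joins C8, the guaiacyl ring and the vinyl group. Nothing else in the molecule can relay to it, so a catalyst must set it, and it controls nothing further.

The Cα hydrogen is doubly benzylic and allylic. Strong base can move the double bond into conjugation, and strong acid can cleave the C8–Cα bond from the electron-rich ring A; either erases the stereocentre. The vinyl group excludes hydrogenolysis and electrophilic oxidants late in the route. The guaiacyl methyl ether must survive the release of four hydroxyls, and the free 7-OH lies ortho to the allyl group and could add to it under acid.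

The side chain sits on C8, next to O1, and not on C6. Ring C must therefore close through the more hindered of the two oxygens that flank the acyl-bearing carbon C4a.

The feature that opens the route is ring A itself. It has oxygens on C5, C7 and C8a and the acyl carbon C4 on C4a, which is an acylphloroglucinol: the pattern of a linear tetraketide closed by Claisen condensation of C4a onto C5. The C3 oxygen is α to C4 and can be carried on the chain terminus.

## Retrosynthesis

**18 from 17.** The four O–benzyl bonds of 17 are cut last. Benzyl is preferred to acetal or silyl groups because it survives lithium amides, Mg(OMe)2 and the acid that closes ring C. An acid-labile group on the C5 oxygen could fall off during ring-C closure and let the hemiketal re-close through the wrong oxygen, giving the 6-substituted isomer. The forward step must spare the vinyl group and the methyl ether, so it uses BCl3 with a cation scavenger at low temperature and not hydrogenolysis.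

**17 from 16, 15, and 13 with 14.** Ring C is opened at O1–C2 to diketone 16, and 16 at C2–C3 to benzoate 15, made from phenol 13 and benzoyl chloride 14. This acyl-transfer route is preferred to oxidative closure of a chalcone. With an oxygen on C5 the peroxide route tends to give aurones, and peroxide would also threaten the vinyl group. The C3 oxygen is already present in the ketone side chain of 13, so no late oxidation is needed. Because 13 has a single free phenol, the forward sequence can only give the 8-substituted flavone.

**13 from 12.** Two O–benzyl bonds are cut to give triol 12. The step must tell three phenols apart. The 4-OH is para to the ketone, unchelated and the most acidic. Of the two chelated ortho hydroxyls, the one between the ketone and the arylallyl group is shielded and more tightly hydrogen-bonded, so it should stay free. This simplifies nothing in the skeleton but fixes the 8- versus 6-regiochemistry.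

**12 from 11 (key disconnection).** Ring A is opened at the bond that becomes C4a–C5, giving the acyclic triketo ester 11. This removes the hexasubstituted benzene ring in one cut. The neighbouring options are Friedel–Crafts acylation of a chiral 2-substituted phloroglucinol, or asymmetric allylation of a preformed acylphloroglucinol. Both put Lewis acid or ambident phenoxide chemistry on a ring that already carries the labile Cα–C8 bond. In 11 every ring oxygen is a carbonyl, C4 and C3 with its oxygen are already attached, and the only stereocentre is one carbon away from the reacting chain. The forward reaction must give C-acylation of chain C6 by the ester, and not aldol closure or O-acylation.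

**11 from 8 and 10; 10 from 9.** The chain is cut at C6–C7 (the future C4a–C4) into diketo ester 8 and Weinreb amide 10, made from (benzyloxy)acetyl chloride 9. Carboxylation is placed before this acylation because 8 has only one terminal acidic site, its methyl group. In the reverse order a methyl and a benzyloxymethylene would compete for the last deprotonation. The forward step needs a polyanion of 8 that reacts at C6 and stops at the ketone.

**8 from 6 and 7.** The C1–C2 bond of the chain (future C5–C6) is cut to the 3-substituted pentane-2,4-dione 6 and dimethyl carbonate 7. Diketone 6 is symmetric, so either methyl group gives the same product.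

**6 from 4 and 5.** The Cα–C bond (future C8–Cα) is cut to cinnamyl carbonate 4 and acetylacetone 5. The stereocentre is set here, on a simple substrate, by an iridium allyl complex that delivers a soft carbon nucleophile to the aryl-bearing allyl terminus. Acetylacetone creates no second stereocentre and already holds five of the eight chain carbons. The forward step needs branched selectivity and face control from the ligand.

**4 from 3, 2 and 1.** Carbonate 4 comes from allylic alcohol 3, which comes from ester 2 by reduction, and 2 from ferulic acid 1 by double benzylation. These are functional-group changes on a commercial cinnamic acid.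

## Roads not taken

**Alternative 1: carbonylative assembly of the ring-C diketone.**
- **Cut:** both bonds to C4 (C4a–C4 and C4–C3), with C4 supplied by carbon monoxide.
- **Forward step:** Pd(OAc)2 with Xantphos couples aryl iodide A2, CO and the enolate of 2-(benzyloxy)-1-phenylethan-1-one A3 to give diketone A1, the O-methoxymethyl ether of 16.
- **Merits:** it is convergent and avoids an ester on the crowded oxygen. Acid would then remove the acetal and close ring C in one operation, which is one step shorter at the end than the chosen sequence from 13.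
- **Weak points:** it builds neither ring A nor the stereocentre. A2 still needs an enantioselective C-allylation of a phloroglucinol, three different oxygen substituents around the ring and an iodination. Oxidative addition and CO insertion must occur at an iodide flanked by two alkoxy groups on a hexasubstituted ring, with a terminal alkene available for Heck-type diversion.
- **Comparison:** the endgame is slightly better than the chosen one. The chosen plan sets against it that a single closure delivers ring A, its acyl group and the C3 oxygen, and that no palladium–CO step runs next to the vinyl group.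

**Alternative 2: phenol, aldehyde and vinylboronate condensation.**
- **Cut:** C8–Cα and Cα–vinyl, with no ring closure.
- **Forward step:** 3,5-bis(benzyloxy)phenol A5, 4-(benzyloxy)-3-methoxybenzaldehyde A6 and dibutyl ethenylboronate A7 condense under a chiral 3,3'-dibrominated binaphthol catalyst to give phenol A4.
- **Merits:** it is the shortest road. One step sets the stereocentre, and the free hydroxyl of A4 is by construction the one next to the new substituent, so the 8-regiochemistry needs no selective protection. Acylation of A4 ortho to that hydroxyl would give 13 in about two steps from purchased materials, against nine for the chosen route.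
- **Weak points:** the unsubstituted vinylboronate and a quinone methide stabilised by a para-alkoxy group are unfavourable partners for catalyst control. A5 can also react para to its hydroxyl. The ring acylation that follows needs Lewis acid on a compound holding benzyl ethers, a vinyl group and the acid-labile C8–Cα bond.
- **Comparison:** this road is clearly better in step count and in regiocontrol of ring C. The chosen plan sets against it a stereocentre made on a simple carbonate by a reaction with a broad record for aryl-substituted allyl systems, and no electrophilic aromatic substitution anywhere.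

**Alternative 3: aryne insertion into phenylpropiolic acid.**
- **Cut:** O1–C8a, C4a–C4 and O1–C2.
- **Forward step:** CsF releases the aryne from silyl triflate A9. 3-Phenylprop-2-ynoic acid A10 adds through oxygen at C8a, the acyl group shifts to C4a, and the phenoxide closes ring C to give chromenone A8.
- **Merits:** three bonds and ring C form in one operation, and the alkoxy group next to C4a directs the carboxylate to C8a.
- **Weak points:** A9 is a hexasubstituted arene that already needs the enantiopure 2-(1-arylallyl)phloroglucinol. The carbon to be attacked is the one shielded by the side chain. The aryne can undergo an ene reaction with the allylic Cα–H. A8 lacks the C3 oxygen, and a late hydroxylation would need either an oxidant that attacks the vinyl group or a strong base next to the acidic Cα–H.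
- **Comparison:** the key step is more convergent than the chosen one, but the route is longer overall and ends with an oxidation the molecule tolerates poorly. The chosen plan carries the C3 oxygen from the start.

Key step: step 8

## Route

Remark: the descriptor of the allylic carbon changes from S (6, 8, 11) to R (12 to 18) only because aromatic ring A outranks the guaiacyl ring in the priority rules; the spatial arrangement is the same throughout.

Remark: the (Ra,Rc,Rc) ligand is assumed to deliver the carbon nucleophile to the face that gives (S)-6, as this catalyst family does with malonate-type nucleophiles; the enantiomeric ligand would be used if the sense proved opposite.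

Remark: 8, 11 and 16 are drawn as keto forms; each is an epimer mixture at one enolisable carbon, which is lost later.

Step 1
Reactants: 1 ferulic acid
Product: 2 benzyl (2E)-3-[4-(benzyloxy)-3-methoxyphenyl]prop-2-enoate
Conditions: BnBr (2.3 equiv), K2CO3 (3 equiv), DMF, 60 °C
Reagents that add atoms: benzyl bromide, BrCc1ccccc1
Why: Williamson alkylation of the phenoxide and O-alkylation of the carboxylate occur together; the benzyl ester is removed in the next step and the benzyl ether stays to the end.

Step 2
Reactants: 2 benzyl (2E)-3-[4-(benzyloxy)-3-methoxyphenyl]prop-2-enoate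
Product: 3 (2E)-3-[4-(benzyloxy)-3-methoxyphenyl]prop-2-en-1-ol
Conditions: i-Bu2AlH (2.6 equiv), CH2Cl2, −78 → 0 °C; aq. potassium sodium tartrate
Reagents that add atoms: none
Why: 1,2-Reduction of the unsaturated ester by the aluminium hydride gives the allylic alcohol and leaves the E-alkene and both aryl ethers untouched; benzyl alcohol is removed by chromatography.

Step 3
Reactants: 3 (2E)-3-[4-(benzyloxy)-3-methoxyphenyl]prop-2-en-1-ol
Product: 4 (2E)-3-[4-(benzyloxy)-3-methoxyphenyl]prop-2-en-1-yl methyl carbonate
Conditions: ClCO2Me (1.3 equiv), pyridine (2 equiv), CH2Cl2, 0 °C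
Reagents that add atoms: methyl chloroformate, COC(=O)Cl
Why: Acylation of the primary allylic alcohol gives the methyl carbonate, which on ionisation releases methoxide as the internal base for step 4.

Step 4
Reactants: 4 (2E)-3-[4-(benzyloxy)-3-methoxyphenyl]prop-2-en-1-yl methyl carbonate; 5 acetylacetone
Product: 6 3-{(1S)-1-[4-(benzyloxy)-3-methoxyphenyl]prop-2-en-1-yl}pentane-2,4-dione
Conditions: [Ir(cod)Cl]2 (2 mol %), (Ra,Rc,Rc)-O,O'-(1,1'-binaphthalene-2,2'-diyl) N,N-bis(1-phenylethyl)phosphoramidite (4 mol %), n-PrNH2 preactivation; 5 (2 equiv), THF, 25–35 °C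
Reagents that add atoms: none
Why: Iridium-catalysed asymmetric allylic alkylation: the cyclometalated iridium phosphoramidite complex ionises the carbonate, and the diketonate attacks the aryl-bearing allyl terminus from the face opposite the metal, giving the branched product. The ligand fixes the face and so sets the stereocentre; the symmetric nucleophile adds no second one.

Step 5
Reactants: 6 3-{(1S)-1-[4-(benzyloxy)-3-methoxyphenyl]prop-2-en-1-yl}pentane-2,4-dione; 7 dimethyl carbonate
Product: 8 methyl 4-{(1S)-1-[4-(benzyloxy)-3-methoxyphenyl]prop-2-en-1-yl}-3,5-dioxohexanoate (both C4 epimers, partly enolised)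
Conditions: LiN(i-Pr)2 (3.1 equiv), THF, −78 → 0 °C; then 7 (1.3 equiv), −78 °C → rt; aq. HCl
Reagents that add atoms: none
Why: The 1,3-diketone dianion (central carbon, then a methyl) is acylated at its terminal carbon by the carbonate, a Claisen-type carboxylation, and the third equivalent of base covers the more acidic product. The allylic stereocentre is β to the carbonyls and sits next to an enolate, so it is not deprotonated.

Step 6
Reactants: 9 (benzyloxy)acetyl chloride
Product: 10 2-(benzyloxy)-N-methoxy-N-methylacetamide
Conditions: MeNH(OMe)·HCl (1.1 equiv), Et3N (2.3 equiv), CH2Cl2, 0 °C → rt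
Reagents that add atoms: N,O-dimethylhydroxylamine hydrochloride, CNOC.Cl
Why: Acylation of the hydroxylamine by the acid chloride gives the Weinreb amide, which acylates carbanions once and stops at the ketone.

Step 7
Reactants: 8 methyl 4-{(1S)-1-[4-(benzyloxy)-3-methoxyphenyl]prop-2-en-1-yl}-3,5-dioxohexanoate; 10 2-(benzyloxy)-N-methoxy-N-methylacetamide
Product: 11 methyl 8-(benzyloxy)-4-{(1S)-1-[4-(benzyloxy)-3-methoxyphenyl]prop-2-en-1-yl}-3,5,7-trioxooctanoate (both C4 epimers, enolised)
Conditions: LiN(i-Pr)2 (3.3 equiv), THF, −78 → −20 °C; then 10 (1.1 equiv), −78 → 0 °C; cold aq. HCl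
Reagents that add atoms: none
Why: The trianion of the 3,5-dioxo ester reacts at C6, its last-formed and most nucleophilic carbon, and the chelated tetrahedral adduct of the Weinreb amide survives until the quench; this is the polyanion acylation used to extend polyketone chains. With C2 held as an enolate the ester cannot be attacked by C6 at this stage.

Step 8
Reactants: 11 methyl 8-(benzyloxy)-4-{(1S)-1-[4-(benzyloxy)-3-methoxyphenyl]prop-2-en-1-yl}-3,5,7-trioxooctanoate
Product: 12 2-(benzyloxy)-1-(3-{(1R)-1-[4-(benzyloxy)-3-methoxyphenyl]prop-2-en-1-yl}-2,4,6-trihydroxyphenyl)ethan-1-one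
Conditions: Mg(OMe)2 (5 equiv, commercial solution), MeOH, 25 → 60 °C; cold 1 M HCl
Reagents that add atoms: none
Why: Mg(OMe)2 converts 11 into a magnesium chelate of the 3,5,7-triketone in which C6 is the carbanion and the ester carbon C1 is the only carbonyl not held as an enolate; C6 attacks C1, methoxide leaves, and the 2-acylcyclohexane-1,3,5-trione tautomerises to the aromatic triol 12. The closest known reaction is the magnesium methoxide Claisen cyclisation of unsubstituted 3,5,7-triketo esters to acylphloroglucinols; the C4 substituent and the C8 ether oxygen are the extension. Ring A closes in a 6-(enolendo)-exo-trig mode and forms the bond that becomes C4a–C5 of the flavone. No stereocentre is created: the allylic carbon was set in step 4, is β to the carbonyls and is not deprotonated by methoxide, and C4 becomes an aromatic carbon, so the epimers of 11 converge. The selectivity needed is C-acylation of C6 by the ester over aldol attack of C2 on the C7 ketone, over O-acylation to a 2-pyrone and over aldol attack of C8 on C3. Magnesium chelation secures it: the ketones are held as enolates and are poor electrophiles, C2 and C8 are not the carbanions of the chelate, and a pyrone formed by O-acylation is reopened by methoxide, while C-acylation is made irreversible by aromatisation. The branch at C4 should favour folded conformers that bring C6 and C1 together.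

Step 9
Reactants: 12 2-(benzyloxy)-1-(3-{(1R)-1-[4-(benzyloxy)-3-methoxyphenyl]prop-2-en-1-yl}-2,4,6-trihydroxyphenyl)ethan-1-one
Product: 13 2-(benzyloxy)-1-(4,6-bis(benzyloxy)-3-{(1R)-1-[4-(benzyloxy)-3-methoxyphenyl]prop-2-en-1-yl}-2-hydroxyphenyl)ethan-1-one
Conditions: BnBr (2.1 equiv), K2CO3 (2.5 equiv), acetone, 25 → 50 °C
Reagents that add atoms: benzyl bromide, BrCc1ccccc1
Why: Williamson etherification takes the unchelated 4-OH first and then the less hindered chelated 6-OH. The 2-OH, between the ketone and the arylallyl group, is shielded and most strongly hydrogen-bonded and should remain free, as in partial alkylation of 3-alkyl-2,4,6-trihydroxyphenyl ketones.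

Step 10
Reactants: 13 2-(benzyloxy)-1-(4,6-bis(benzyloxy)-3-{(1R)-1-[4-(benzyloxy)-3-methoxyphenyl]prop-2-en-1-yl}-2-hydroxyphenyl)ethan-1-one; 14 benzoyl chloride
Product: 15 3,5-bis(benzyloxy)-2-[(benzyloxy)acetyl]-6-{(1R)-1-[4-(benzyloxy)-3-methoxyphenyl]prop-2-en-1-yl}phenyl benzoate
Conditions: 14 (1.3 equiv), Et3N (2 equiv), DMAP (0.2 equiv), CH2Cl2, 0 °C → rt
Reagents that add atoms: none
Why: DMAP-catalysed O-acylation of the one remaining phenol places the future C2 and ring B on the oxygen that becomes O1.

Step 11
Reactants: 15 3,5-bis(benzyloxy)-2-[(benzyloxy)acetyl]-6-{(1R)-1-[4-(benzyloxy)-3-methoxyphenyl]prop-2-en-1-yl}phenyl benzoate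
Product: 16 2-(benzyloxy)-1-(4,6-bis(benzyloxy)-3-{(1R)-1-[4-(benzyloxy)-3-methoxyphenyl]prop-2-en-1-yl}-2-hydroxyphenyl)-3-phenylpropane-1,3-dione (both C2 epimers, enolised)
Conditions: LiN(SiMe3)2 (2.5 equiv), THF, −78 → −10 °C; AcOH
Reagents that add atoms: none
Why: Baker–Venkataraman rearrangement: the ketone enolate attacks the neighbouring benzoate through a six-membered transition state and the diketonate–phenoxide is the thermodynamic sink. A silylamide at low temperature deprotonates the α-alkoxy ketone far faster than the hindered Cα–H.

Step 12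
Reactants: 16 2-(benzyloxy)-1-(4,6-bis(benzyloxy)-3-{(1R)-1-[4-(benzyloxy)-3-methoxyphenyl]prop-2-en-1-yl}-2-hydroxyphenyl)-3-phenylpropane-1,3-dione
Product: 17 3,5,7-tris(benzyloxy)-8-{(1R)-1-[4-(benzyloxy)-3-methoxyphenyl]prop-2-en-1-yl}-2-phenyl-4H-chromen-4-one
Conditions: p-TsOH·H2O (0.2 equiv), toluene, 70 °C
Reagents that add atoms: none
Why: Acid-catalysed cyclodehydration (hemiketal formation, then loss of water) gives the chromenone. Only one phenol is free and the benzyl ethers are stable to this acid, so ring C can close only to the 8-substituted isomer.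

Step 13
Reactants: 17 3,5,7-tris(benzyloxy)-8-{(1R)-1-[4-(benzyloxy)-3-methoxyphenyl]prop-2-en-1-yl}-2-phenyl-4H-chromen-4-one
Product: 18 3,5,7-trihydroxy-8-[(1R)-1-(4-hydroxy-3-methoxyphenyl)prop-2-en-1-yl]-2-phenyl-4H-chromen-4-one
Conditions: BCl3 (8 equiv), C6HMe5 (12 equiv), CH2Cl2, −78 °C; MeOH
Reagents that add atoms: none
Why: Lewis-acid debenzylation of aryl benzyl ethers with pentamethylbenzene as a non-basic cation trap removes all four benzyl groups at −78 °C. The aryl methyl ether and the vinyl group should survive, and the trap keeps benzyl cations off the electron-rich rings.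

## Compound list

1 | ferulic acid, (2E)-3-(4-hydroxy-3-methoxyphenyl)prop-2-enoic acid | COc1cc(/C=C/C(=O)O)ccc1O | starting material
2 | benzyl (2E)-3-[4-(benzyloxy)-3-methoxyphenyl]prop-2-enoate | COc1cc(/C=C/C(=O)OCc2ccccc2)ccc1OCc1ccccc1 | intermediate
3 | (2E)-3-[4-(benzyloxy)-3-methoxyphenyl]prop-2-en-1-ol | COc1cc(/C=C/CO)ccc1OCc1ccccc1 | intermediate
4 | (2E)-3-[4-(benzyloxy)-3-methoxyphenyl]prop-2-en-1-yl methyl carbonate | COC(=O)OC/C=C/c1ccc(OCc2ccccc2)c(OC)c1 | intermediate
5 | acetylacetone (pentane-2,4-dione) | CC(=O)CC(C)=O | starting material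
6 | 3-{(1S)-1-[4-(benzyloxy)-3-methoxyphenyl]prop-2-en-1-yl}pentane-2,4-dione | C=C[C@H](c1ccc(OCc2ccccc2)c(OC)c1)C(C(C)=O)C(C)=O | intermediate
7 | dimethyl carbonate | COC(=O)OC | starting material
8 | methyl 4-{(1S)-1-[4-(benzyloxy)-3-methoxyphenyl]prop-2-en-1-yl}-3,5-dioxohexanoate (C4 epimers) | C=C[C@H](c1ccc(OCc2ccccc2)c(OC)c1)C(C(C)=O)C(=O)CC(=O)OC | intermediate
9 | (benzyloxy)acetyl chloride | O=C(Cl)COCc1ccccc1 | starting material
10 | 2-(benzyloxy)-N-methoxy-N-methylacetamide | CON(C)C(=O)COCc1ccccc1 | intermediate
11 | methyl 8-(benzyloxy)-4-{(1S)-1-[4-(benzyloxy)-3-methoxyphenyl]prop-2-en-1-yl}-3,5,7-trioxooctanoate (C4 epimers) | C=C[C@H](c1ccc(OCc2ccccc2)c(OC)c1)C(C(=O)CC(=O)COCc1ccccc1)C(=O)CC(=O)OC | intermediate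
12 | 2-(benzyloxy)-1-(3-{(1R)-1-[4-(benzyloxy)-3-methoxyphenyl]prop-2-en-1-yl}-2,4,6-trihydroxyphenyl)ethan-1-one | C=C[C@H](c1ccc(OCc2ccccc2)c(OC)c1)c1c(O)cc(O)c(C(=O)COCc2ccccc2)c1O | intermediate
13 | 2-(benzyloxy)-1-(4,6-bis(benzyloxy)-3-{(1R)-1-[4-(benzyloxy)-3-methoxyphenyl]prop-2-en-1-yl}-2-hydroxyphenyl)ethan-1-one | C=C[C@H](c1ccc(OCc2ccccc2)c(OC)c1)c1c(OCc2ccccc2)cc(OCc2ccccc2)c(C(=O)COCc2ccccc2)c1O | intermediate
14 | benzoyl chloride | O=C(Cl)c1ccccc1 | starting material
15 | 3,5-bis(benzyloxy)-2-[(benzyloxy)acetyl]-6-{(1R)-1-[4-(benzyloxy)-3-methoxyphenyl]prop-2-en-1-yl}phenyl benzoate | C=C[C@H](c1ccc(OCc2ccccc2)c(OC)c1)c1c(OCc2ccccc2)cc(OCc2ccccc2)c(C(=O)COCc2ccccc2)c1OC(=O)c1ccccc1 | intermediate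
16 | 2-(benzyloxy)-1-(4,6-bis(benzyloxy)-3-{(1R)-1-[4-(benzyloxy)-3-methoxyphenyl]prop-2-en-1-yl}-2-hydroxyphenyl)-3-phenylpropane-1,3-dione (C2 epimers) | C=C[C@H](c1ccc(OCc2ccccc2)c(OC)c1)c1c(OCc2ccccc2)cc(OCc2ccccc2)c(C(=O)C(OCc2ccccc2)C(=O)c2ccccc2)c1O | intermediate
17 | 3,5,7-tris(benzyloxy)-8-{(1R)-1-[4-(benzyloxy)-3-methoxyphenyl]prop-2-en-1-yl}-2-phenyl-4H-chromen-4-one | C=C[C@H](c1ccc(OCc2ccccc2)c(OC)c1)c1c(OCc2ccccc2)cc(OCc2ccccc2)c2c(=O)c(OCc3ccccc3)c(-c3ccccc3)oc12 | intermediate
18 | 3,5,7-trihydroxy-8-[(1R)-1-(4-hydroxy-3-methoxyphenyl)prop-2-en-1-yl]-2-phenyl-4H-chromen-4-one (CNP0417789.1) | C=C[C@H](c1ccc(O)c(OC)c1)c1c(O)cc(O)c2c(=O)c(O)c(-c3ccccc3)oc12 | target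

## Step count and risks

Total: 13 steps. Longest linear sequence: 12 steps (steps 1–5 and 7–13, from 1 to 18); step 6 is a one-step side branch.

**Step 8 (key step).**
- What may go wrong: the substituted C4 resists enolisation, so the magnesium chelate may engage the β-keto ester end and deactivate the ester. Closure then slows, and O-acylation to a 2-pyrone, aldol closure of C2 onto C7, or retro-Claisen loss of an acyl group from the crowded C4 can take over.
- Fallback: reverse the order of ring formation and allylation, so that the Claisen-type ring synthesis is no longer asked to tolerate the branch. The fallback sets out from carbonate 4. The partner is 2-(benzyloxy)-1-(2,4,6-trihydroxyphenyl)ethan-1-one F1, made by Hoesch acylation of phloroglucinol with (benzyloxy)acetonitrile (ZnCl2, HCl, Et2O, then hot water). The monoanion of F1 is a vinylogous 1,3-diketonate and is used as the soft carbon nucleophile under the catalyst of step 4, with F1 in excess to suppress a second allylation. This gives 12 directly, where the route is rejoined. The open point is O- versus C-allylation; an aryl allyl ether of so acidic a phenol should re-ionise and drain to the C-allylated product.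

**Step 4.**
- What may go wrong: the diketonate can bind iridium as an O,O-chelate and slow turnover, and a slow reaction with an electron-rich cinnamyl system invites loss of branched selectivity and of enantiopurity.
- Fallback: use the benchmark nucleophile and build the diketone afterwards. From 4, the same catalyst with dimethyl malonate gives dimethyl 2-{(1S)-1-[4-(benzyloxy)-3-methoxyphenyl]prop-2-en-1-yl}propanedioate F2. Krapcho demethoxycarbonylation (NaCl, wet DMSO, 150 °C) gives methyl (3R)-3-[4-(benzyloxy)-3-methoxyphenyl]pent-4-enoate F3. Claisen condensation with the lithium enolate of methyl acetate (3 equiv) gives methyl (5R)-5-[4-(benzyloxy)-3-methoxyphenyl]-3-oxohept-6-enoate F4. The dianion of F4 (NaH, then n-BuLi) is acetylated at C4 with N-methoxy-N-methylacetamide to give 8, where the route is rejoined. This replaces steps 4 and 5 at the cost of two extra steps.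

**Step 7.**
- What may go wrong: trianion formation may be incomplete on the crowded substrate, the carbanion may take a proton from the α-methylene of 10 instead of adding, and neutral 11 may lactonise during work-up.
- Fallback: tie up the keto ester as a pyrone so that only a dianion is needed. From 8, DBU in hot toluene gives 5-{(1R)-1-[4-(benzyloxy)-3-methoxyphenyl]prop-2-en-1-yl}-4-hydroxy-6-methyl-2H-pyran-2-one F5. Its dianion (LiN(i-Pr)2, 2.2 equiv) is acylated at the 6-methyl group by 10 to give 6-[3-(benzyloxy)-2-oxopropyl]-5-{(1R)-1-[4-(benzyloxy)-3-methoxyphenyl]prop-2-en-1-yl}-4-hydroxy-2H-pyran-2-one F6. Mg(OMe)2 in methanol opens the lactone to the magnesium enolate of 11, with C4 already in its enolate form, and closes ring A in the same flask. The route is rejoined at 12.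

**Step 9.**
- What may go wrong: site selectivity between the two chelated hydroxyls may be poor, and ring carbon C5 may be benzylated.
- Fallback: protect all three phenols and unmask one. From 12, excess BnBr with K2CO3 in DMF gives 2-(benzyloxy)-1-(2,4,6-tris(benzyloxy)-3-{(1R)-1-[4-(benzyloxy)-3-methoxyphenyl]prop-2-en-1-yl}phenyl)ethan-1-one F7. MgBr2·OEt2 in toluene–ether then cleaves one aryl benzyl ether ortho to the ketone by chelation. The ether wedged between the ketone and the arylallyl group is twisted out of conjugation and should be the one cleaved, which returns 13.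

**Step 11.**
- What may go wrong: acyl transfer may be slow because ketone and ester are both twisted by their ortho neighbours, and forcing the base risks a 1,3-proton shift of the Cα hydrogen into conjugation.
- Fallback: form C2–C3 by aldol chemistry under weaker base and oxidise afterwards. From 13, Claisen–Schmidt condensation with benzaldehyde (KOH, EtOH, rt) gives (2Z)-2-(benzyloxy)-1-(4,6-bis(benzyloxy)-3-{(1R)-1-[4-(benzyloxy)-3-methoxyphenyl]prop-2-en-1-yl}-2-hydroxyphenyl)-3-phenylprop-2-en-1-one F8. Oxidative cyclisation with catalytic I2 in DMSO at 110 °C then gives 17 and bypasses 15 and 16.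

## Further compounds

F1 | step 8 | 2-(benzyloxy)-1-(2,4,6-trihydroxyphenyl)ethan-1-one | O=C(COCc1ccccc1)c1c(O)cc(O)cc1O
F2 | step 4 | dimethyl 2-{(1S)-1-[4-(benzyloxy)-3-methoxyphenyl]prop-2-en-1-yl}propanedioate | C=C[C@H](c1ccc(OCc2ccccc2)c(OC)c1)C(C(=O)OC)C(=O)OC
F3 | step 4 | methyl (3R)-3-[4-(benzyloxy)-3-methoxyphenyl]pent-4-enoate | C=C[C@H](c1ccc(OCc2ccccc2)c(OC)c1)CC(=O)OC
F4 | step 4 | methyl (5R)-5-[4-(benzyloxy)-3-methoxyphenyl]-3-oxohept-6-enoate | C=C[C@H](c1ccc(OCc2ccccc2)c(OC)c1)CC(=O)CC(=O)OC
F5 | step 7 | 5-{(1R)-1-[4-(benzyloxy)-3-methoxyphenyl]prop-2-en-1-yl}-4-hydroxy-6-methyl-2H-pyran-2-one | C=C[C@H](c1ccc(OCc2ccccc2)c(OC)c1)c1c(O)cc(=O)oc1C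
F6 | step 7 | 6-[3-(benzyloxy)-2-oxopropyl]-5-{(1R)-1-[4-(benzyloxy)-3-methoxyphenyl]prop-2-en-1-yl}-4-hydroxy-2H-pyran-2-one | C=C[C@H](c1ccc(OCc2ccccc2)c(OC)c1)c1c(O)cc(=O)oc1CC(=O)COCc1ccccc1
F7 | step 9 | 2-(benzyloxy)-1-(2,4,6-tris(benzyloxy)-3-{(1R)-1-[4-(benzyloxy)-3-methoxyphenyl]prop-2-en-1-yl}phenyl)ethan-1-one | C=C[C@H](c1ccc(OCc2ccccc2)c(OC)c1)c1c(OCc2ccccc2)cc(OCc2ccccc2)c(C(=O)COCc2ccccc2)c1OCc1ccccc1
F8 | step 11 | (2Z)-2-(benzyloxy)-1-(4,6-bis(benzyloxy)-3-{(1R)-1-[4-(benzyloxy)-3-methoxyphenyl]prop-2-en-1-yl}-2-hydroxyphenyl)-3-phenylprop-2-en-1-one | C=C[C@H](c1ccc(OCc2ccccc2)c(OC)c1)c1c(OCc2ccccc2)cc(OCc2ccccc2)c(C(=O)/C(OCc2ccccc2)=C/c2ccccc2)c1O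
A1 | alternative 1 | 2-(benzyloxy)-1-(4,6-bis(benzyloxy)-3-{(1R)-1-[4-(benzyloxy)-3-methoxyphenyl]prop-2-en-1-yl}-2-(methoxymethoxy)phenyl)-3-phenylpropane-1,3-dione | C=C[C@H](c1ccc(OCc2ccccc2)c(OC)c1)c1c(OCc2ccccc2)cc(OCc2ccccc2)c(C(=O)C(OCc2ccccc2)C(=O)c2ccccc2)c1OCOC
A2 | alternative 1 | 1,5-bis(benzyloxy)-2-{(1R)-1-[4-(benzyloxy)-3-methoxyphenyl]prop-2-en-1-yl}-4-iodo-3-(methoxymethoxy)benzene | C=C[C@H](c1ccc(OCc2ccccc2)c(OC)c1)c1c(OCc2ccccc2)cc(OCc2ccccc2)c(I)c1OCOC
A3 | alternative 1 | 2-(benzyloxy)-1-phenylethan-1-one | O=C(COCc1ccccc1)c1ccccc1
A4 | alternative 2 | 3,5-bis(benzyloxy)-2-{(1R)-1-[4-(benzyloxy)-3-methoxyphenyl]prop-2-en-1-yl}phenol | C=C[C@H](c1ccc(OCc2ccccc2)c(OC)c1)c1c(O)cc(OCc2ccccc2)cc1OCc1ccccc1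
A5 | alternative 2 | 3,5-bis(benzyloxy)phenol | Oc1cc(OCc2ccccc2)cc(OCc2ccccc2)c1
A6 | alternative 2 | 4-(benzyloxy)-3-methoxybenzaldehyde | COc1cc(C=O)ccc1OCc1ccccc1
A7 | alternative 2 | dibutyl ethenylboronate | C=CB(OCCCC)OCCCC
A8 | alternative 3 | 5,7-bis(benzyloxy)-8-{(1R)-1-[4-(benzyloxy)-3-methoxyphenyl]prop-2-en-1-yl}-2-phenyl-4H-chromen-4-one | C=C[C@H](c1ccc(OCc2ccccc2)c(OC)c1)c1c(OCc2ccccc2)cc(OCc2ccccc2)c2c(=O)cc(-c3ccccc3)oc12
A9 | alternative 3 | 3,5-bis(benzyloxy)-2-{(1R)-1-[4-(benzyloxy)-3-methoxyphenyl]prop-2-en-1-yl}-6-(trimethylsilyl)phenyl trifluoromethanesulfonate | C=C[C@H](c1ccc(OCc2ccccc2)c(OC)c1)c1c(OCc2ccccc2)cc(OCc2ccccc2)c([Si](C)(C)C)c1OS(=O)(=O)C(F)(F)F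
A10 | alternative 3 | 3-phenylprop-2-ynoic acid | OC(=O)C#Cc1ccccc1
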